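Count what stays of substrate and partner, not what has been made.

    crystals ⇌ first product, rate k1*(cs1 - [first product]) while solid is left; crystals form when [first product] > cs1 (cs1 = 17 mM, k1 = 3.42 s⁻¹)
    partner + first product → double product (k2 = 0.00526 M⁻¹ s⁻¹)
    substrate + partner → first product (k3 = 0.186 M⁻¹ s⁻¹)

| setting | north-east | north-west | north | east | south-east |
|---|---|---|---|---|---|
| substrate | 0.60 M | 1.0 M | 1.5 M | 2.5 M | 3.0 M |
| partner | 1.10 M | 1.10 M | 1.10 M | 1.10 M | 1.10 M |
| time | 15 s | 15 s | 15 s | 15 s | 15 s |

- [first product] (only what is free in solution) at the end for north-east, north-west, north, east, south-east, in this order
- the course of these numbers from the first flask to the last (rises, then falls / hardly changes / falls all the way / rises all the way / falls, then rises)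

- for first product the crystals are counted in
- as a solid, counted per litre of solution: crystals
- the concentration of first product that is asked is that of its free form alone
- "hardly changes" means that all values lie within two and a half points (for a concentration: within two and a half percent of the largest)
- run time (north-east): 15 s

I turned the question round: for the row to hardly change, its values would have to lie within the stated margin of the largest, which asks that the excess of free first product M over the solubility c = 17 mM be nearly the same from flask to flask. So I asked what holds M above c. Crystals take up an excess with a half-life of 0.203 s, shorter than the 3.4 s half-life of substrate in north-east. M therefore rides in a quasi-steady state, where crystallising, κ(M − c), matches production, kSP; S and P are substrate and partner, k the rate constant of their step, κ the dissolution coefficient. Hence M ≈ c + gSP, with g = k/κ = 0.0544 M⁻¹, the overshoot above solubility per unit of SP.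

I dropped the loss to double product, whose half-life in north-east, 120 s, is longer than the run of 15 s. S and P then fall one for one, so D = P − S stays at its charged value, and the fraction of substrate left is D/(Pe^(kDt) − S), with charged S and P.

North-east keeps 13.0% of its substrate, which gives an overshoot of 2.46 mM. North-west keeps 22.0%, for 3.84 mM. South-east, where partner is the limiting reagent, keeps 63.4%, for 0.360 mM. That spread is 16.7% of my highest M, far outside the margin, and north-west overshoots more than north-east or south-east, so I committed to this course of the row: rises, then falls.

The forecast gave 0.0195 M, 0.0209 M, 0.0207 M, 0.018 M and 0.0174 M, rises, then falls, holding that “production is highest when substrate and partner are nearly matched”.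

The simulation gave 0.0195 M, 0.0209 M, 0.0207 M, 0.0180 M and 0.0174 M: rises, then falls. With the 13% of substrate and 52% of partner left in north-east, g gives an overshoot of 2.46 mM. South-east, with 63% and 0.31% left, gets 0.359 mM. Without the low solubility of first product the row changed its shape: north-east read 0.501 M against 0.0195 M, and south-east read 1.08 M against 0.0174 M.

(The numbers of this flask are those of an exercise.)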